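Readings and results are calculated with made-up constants; scatter was added.

The closed, stirred vessel at 25 °C had been followed to 10 h, and I had to say what it held and which next step would bring more target.

| flask | starting material | second substrate | capture agent | free catalyst | temperature | remark | time |
|---|---|---|---|---|---|---|---|
| beta | 0.010 M | 0.020 M | 0.50 mM | 0.25 mM | 25 °C | the very flask that is asked about, followed so far |  |
| gamma | 0.010 M | 0.020 M | 0.50 mM | 0.12 mM | 31 °C | run made earlier |  |
| flask | 0.010 M | 0.0200 M | 0.500 mM | 0.25 mM | 25 °C |  | 10 h |

| run | time / min | target / % | starting material / % |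
|---|---|---|---|
| beta | 50.0 | 27.8 | 72.0 |
| beta | 80.0 | 30.1 | 67.6 |
| beta | 120 | 34.9 | 67.0 |
| beta | 180 | 32.6 | 65.3 |
| beta | 240 | 34.6 | 65.4 |
| beta | 360 | 35.1 | 65.8 |
| beta | 600 | 33.6 | 65.9 |
| gamma | 0.667 | 0.9 | 96.0 |
| gamma | 2.00 | 3.9 | 97.5 |
| gamma | 3.00 | 2.4 | 97.0 |
| gamma | 5.00 | 3.4 | 94.3 |
| gamma | 8.00 | 7.7 | 92.9 |
| gamma | 10.0 | 7.1 | 93.2 |
| gamma | 12.0 | 8.8 | 91.4 |

(readings scatter by 1 percentage point)

- Wednesday's: change nothing and wait 3.0 h more
- Friday's: at 10 h add free catalyst, 50.0% of the amount charged, then wait 3.0 h
- Saturday's: at 10 h raise the temperature by 15 K, then wait 3.0 h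
- Sunday's: at 10 h take out 90% of the target then present, then wait 3.0 h

- removed target is counted in
- additions bring no volume worth counting

- target, in percent of the starting material first charged, at 10 h
- the option that brings most further target ("none" if no option brings more than 2 percentage points) (Wednesday's / Friday's / Saturday's / Sunday's / none)
- target present, with what was taken out counted in, in percent of the starting material first charged, after Wednesday's
- target present, with what was taken out counted in, in percent of the starting material first charged, after Saturday's

In this flask the target readings lay flat from 180 min on, at 34.0% on average, while starting material stood near 65.9%. I assumed, without proof from the readings, that capture agent was taking free catalyst one for one. That left c(capture agent) at 0.250 mM of 0.500 mM, and in my reckoning waiting, heating and removing target brought nothing.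

For Friday's, my first round used the turnover number, 13.6 target per catalyst charged, so the added 0.125 mM gave 17 percentage points. But that number belonged to a capture agent running down from 0.500 mM, and I took turnovers per catalyst to go inversely with c(capture agent). So I went round again. The plateau read in this flask gave 4.90 mM for the reach, the target made per unit fall in ln c(capture agent). I reckoned that Friday's, with the added catalyst captured one for one as well, would take c(capture agent) from 0.250 mM to 0.125 mM, and that this would give 34 points, more than the first round.

The forecast, in the words “I favour slow capture of free catalyst”, gave 34.2% now, 34.4% after Wednesday's and 34.8% after Saturday's, and it picked Friday's, as I did.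

The simulation gave 33.9% now, 33.9% after Wednesday's, 33.9% after Saturday's and Friday's as the best option, with 44 points further target against 0 points for Wednesday's, 0 points for Saturday's and 0 points for Sunday's.

    catalyst intermediate B → free catalyst + second product (k = 2.94 min⁻¹, Ea = 77.0 kJ mol⁻¹)
    catalyst intermediate B + capture agent → trapped intermediate (k = 212 M⁻¹ min⁻¹, Ea = 38.0 kJ mol⁻¹)
    second substrate + free catalyst ⇌ catalyst intermediate B (K = 485 M⁻¹, k = 2890 M⁻¹ min⁻¹, Ea = 44.0 kJ mol⁻¹, ΔH = −20.0 kJ mol⁻¹)
    catalyst intermediate A → free catalyst + target (k = 2.34 min⁻¹, Ea = 85.0 kJ mol⁻¹)
    starting material + free catalyst ⇌ catalyst intermediate A (K = 260 M⁻¹, k = 21000 M⁻¹ min⁻¹, Ea = 43.0 kJ mol⁻¹, ΔH = −49.0 kJ mol⁻¹)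
    (constants at 25 °C)

Friday's brought more than my 34 points. At 600 min the flask held 50% of its capture agent, with 100% of the catalyst charged as trapped intermediate. A neighbouring flask was charged with 1.0 × 10⁻⁴ M of free catalyst. I carried the reach over unchanged, with capture one for one taking c(capture agent) in that neighbouring flask from 0.500 mM to 0.400 mM, and reckoned 10.9% target. That neighbouring flask held 10.0% target at 600 min, with 80% of its capture agent left.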